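The data were generated by integration for an exercise; the scatter is artificial.

Time is the axis of Monday's run, and temperature stays out of it: every reading stands at 40 °C, so what heating does remains a guess.

all flasks: G 0.80 M; L 40 mM; temperature 40 °C

| charge | remark | time |
|---|---|---|
| Monday's | the very flask that is asked about, followed so far |  |
| flask |  | 15 h |

Monday's run (percent of the G charged)

| time / h | E / % |
|---|---|
| 1.33 | 22.6 |
| 2.50 | 41.4 |
| 4.00 | 56.2 |
| 5.00 | 61.2 |
| 6.00 | 63.5 |
| 8.00 | 70.3 |
| 10.0 | 74.7 |

(scatter of a reading: 1 percentage point)

- west: at 15 h add L, 50.0 % of the amount charged, then wait 15 h
- south: at 15 h raise the temperature by 15 K, then wait 15 h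
- north-west: change nothing and wait 15 h more
- east: at 15 h take out 90 % of the E then present, then wait 15 h

- E, in percent of the G first charged, at 15 h
- what to do for the largest gain in E; "none" if nothing gains more than 2 percentage points (west / south / north-west / east / none)
- E present, with what was taken out counted in, in percent of the G first charged, after north-west
- E present, with what was taken out counted in, in percent of the G first charged, after east

- E that was removed still counts
- additions bring no volume worth counting
- the earlier runs do not show what temperature does; that part of a forecast is a guess

The readings climb fast, then flatten with 25.3 % of the charge not E at 10.0 h. So the number to watch is the apparent first-order constant (pseudo-first-order), the fall in the logarithm of the unconverted fraction per hour. From 1.33 h to 4.00 h it reads 0.213 h⁻¹, but from 4.00 h to 10.0 h it reads 0.0915 h⁻¹, which is lower. A plain first-order law keeps this constant the same at every time.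

Drawn as a straight line against the mean E of each span, the constant reaches zero at the ceiling, 85.0 % of the charge. This is a reading, with the readings' scatter in it. Read as catalyst death, it gives a turnover number of 17.0 E per L charged. A reversible step is another reading of the same bend, but this reckoning commits to catalyst death.

Along that line, the ratio of unconverted charge to room under the ceiling grows exponentially at 0.0700 h⁻¹. From 2.45 at 10.0 h, it puts E at 79.0 % at 15 h and 83.3 % after 15 h more. In this reckoning east, with removed E counted, reaches that same figure. In this reckoning west raises the ceiling by 43 percentage points, more than the 21 points reckoned as not E at 15 h, so this reckoning picks west.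

The forecast differs: 80 % now, 82 % after north-west, 92 % after east, and east as best, on the ground that “Removing E restarts the reaction”.

The flask gives 77.8 % at 15 h, and 82.3 % after north-west and 82.3 % after east. West gains 16 points, more than south's 5 points and the 4.4 points of east, so the answer is west.

    G + J → J + E (k = 0.00320 L mol⁻¹ s⁻¹, Ea = 70.0 kJ mol⁻¹)
    G + J → D (k = 1.90 × 10⁻⁴ L mol⁻¹ s⁻¹, Ea = 83.0 kJ mol⁻¹)
    L → J (k = 4.30 × 10⁻⁴ s⁻¹, Ea = 96.0 kJ mol⁻¹)
    (constants at 40 °C)

The same reckoning carried to 40 h gives 84.2 %, still under the ceiling. The same flask, read at that time, holds E at 83.2 %, G at 12 % and J at 1.17 % of the catalyst charged.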